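## Structural features

The target is a 2,3-dihydro-1-benzofuran: the dihydrofuran ring O1–C2–C3–C3a–C7a is fused to the benzo ring C3a–C4–C5–C6–C7–C7a. It carries a 4-hydroxyphenyl group on C2, a secondary carboxamide on C3 and an (E)-acrylamide on C5, and each amide nitrogen bears a 4-guanidinobutyl (agmatine) chain. The only stereocentres are the neighbours C2 and C3, both R, with the aryl and carboxamide groups trans. C3–H is benzylic, α to a carbonyl group and β to the ring oxygen, so it epimerises easily and can start an E1cB opening of the O1–C2 bond; because trans is the more stable arrangement, C3 corrects itself as long as C2 is intact, and C2 is the centre that has to be secured. The C2–O1 bond is a benzylic ether activated by the para-oxygenated aryl group and can ionise in strong acid; the cinnamamide double bond excludes hydrogenolysis; the two guanidines and the phenol must stay masked to the end. The real difficulty is therefore the absolute configuration at C2, together with the need to keep C3 free of a carbonyl group while hot or basic steps are run. The key step uses the fact that C5 is para to C7a, the carbon bearing O1: this is the pattern a 2-alkoxyfuran leaves (its C2 becoming C7a, its ring oxygen ending on C5) after [4+2] addition to an alkyne (C3a and C4) and opening of the oxygen bridge. The atoms O1, C2 and C3 act as the tether between furan and alkyne, so the same event closes the dihydrofuran ring while the two stereocentres, set earlier in an open chain, are only carried along.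

## Logic of the disconnections

**26 back to 25.** The four N–CO2tBu bonds and the aryl O–tBu bond are cut. Guanidines and phenol must be masked through palladium, oxidation and coupling chemistry, and hydrogenolysis is excluded by the alkene, so all masks are chosen to fall in one acid step. The gain is a neutral, chromatographable 25. The forward step must not ionise C2–O1.

**25 back to 21 and 24; 24 back to 22 and 23.** The two amide C–N bonds are cut, and in the side branch the guanidine C–N bond. Both arms use the same amine, so one coupling serves two sites and removes both polar chains at once. The forward step must activate the C3 carboxyl group without E1cB ring opening; epimerisation at C3 is tolerable because trans is favoured.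

**21 back to 19 and 18.** The C3 carboxyl carbon is taken back to a CH2–O–Si group (change of oxidation level, then the O–Si bond). An sp3 carbinol on C3 keeps C3–H non-acidic through the etherification, the cycloaddition and the Heck reaction. The forward oxidation has to pass through 20 without β-elimination of O1.

**18 back to 16 and 17; 16 back to 15.** The bond between C5 and the alkene carbon is cut, then the O–S bond of the sulfonate. The C5 oxygen is exactly what the cycloaddition leaves behind, and a triflate turns it into a carbon electrophile. This reduces the problem to a phenol and asks for an E-selective Heck reaction on an electron-rich aryl triflate.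

**15 back to 13 (through 14).** The bonds C3a–C7a and C4–C5 are cut. All six benzo carbons then come from a furan and an alkyne, both rings are made in one operation, and the stereocentres sit untouched in the tether. The forward step needs an unactivated alkyne to add before the acid-sensitive alkoxyfuran decomposes, and the bridge must open at C7a.

**13 back to 12, and 12 back to 10 and 11.** The alkyne C–Si bond (a mask) and the O–C(furyl) bond are cut. The ether is formed at oxygen, so the carbinol C–O bond and its configuration are untouched, and the mask keeps copper away from the alkyne. The forward step must couple a hindered secondary alcohol without silyl migration.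

**10 back to 7 and 8 (through 9).** The C–C bond between the carbinol carbon and the propargylic carbon is cut. One step then sets both stereocentres in the anti relationship that becomes trans in the ring, and the molecule falls into an aromatic aldehyde and a four-carbon chiral unit. The forward step needs clean chirality transfer from mesylate to allene to product and a closed transition state.

**7 back to 6, 5, 4, 2 and 1.** The O–S, O–Si and acetal C–O bonds are cut, and the alkyne is traced to an aldehyde by a one-carbon homologation. The stereocentre of 7 maps onto C2 of a three-carbon sugar, so the absolute configuration comes from the chiral pool. This demands the S enantiomer of 1 and no enolisation of the α-alkoxy aldehyde.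

## Other disconnections considered

**Alternative 1:** The cut is the C2–C3 bond alone; O1–C2 and the benzo ring are already present in the aryl diazoacetate A1 (methyl 2-[5-bromo-2-({4-[(triisopropylsilyl)oxy]benzyl}oxy)phenyl]-2-diazoacetate).
- **Forward step.** Rh2(S-PTTL)4, the dirhodium tetracarboxylate of N-phthaloyl-(S)-tert-leucine, would expel N2 from A1. The carbene would insert into one of the two enantiotopic C–H bonds of the ArO–CH2–Ar group through a five-membered transition state, closing the dihydrofuran ring.
- **In favour.** An ether-activated, electron-rich benzylic C–H bond is the best kind of site for such an insertion. Both stereocentres arise in one catalytic step, C3 is at the ester level from the start, the C5 bromide is ready for a Heck reaction, and the phenol silyl ether can be removed with fluoride without touching the alkene.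
- **Against.** A concerted insertion of this type is expected to place aryl and ester cis. The direct product should therefore be the cis ester A2 (2R,3S), not the trans ester A3 (2R,3R); A3 would follow only after base-mediated epimerisation at C3. The catalyst enantiomer that leads to 2R would have to be established, the enantiomeric purity is that of the catalytic step, and a diazo compound must be prepared and handled.
- **Comparison.** Structurally it forms one ring bond where the chosen plan forms two and a whole arene. Mechanistically it rests on closer analogy than the furan cycloaddition and is the better plan on that point. In step economy it is clearly better (about nine steps from a bromohydroxyphenylacetate against sixteen). The chosen plan is stronger only in taking C2 from a chiral-pool centre by a transfer of known sense and in carrying no epimerisable ester. The end game (Heck, amidation, acidolysis) is the same, so there the two are equal.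

**Alternative 2:** The cuts are O1–C2 and C2–C3; C2 arrives as a one-carbon unit. The partners are the quinone methide precursor A4 (methyl 2-(5-bromo-2-hydroxyphenyl)-2-[(4-methylphenyl)sulfonyl]acetate) and the chiral sulfonium salt A5 ((2R,5R)-1-[4-(benzyloxy)benzyl]-2,5-dimethylthiolan-1-ium bromide).
- **Forward step.** Cs2CO3 would eliminate sulfinate from A4 to give an ortho-quinone methide with the ester on its exocyclic carbon, and would deprotonate A5 to the benzylide. The ylide carbon adds to the methide carbon (C2–C3), the ring rearomatises to a phenoxide, and this displaces the thiolane at C2 (O1–C2) to give A6.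
- **In favour.** The plan is convergent. Anti-periplanar displacement from the less crowded betaine should give trans directly, ester and bromide are in place, and the conditions are mild.
- **Against.** An ester-substituted quinone methide is a very strong electrophile and can oligomerise or be trapped by other nucleophiles. The face selectivity of a semi-stabilised benzylide with an electron-rich aryl group is the only source of the C2 configuration and is eroded if betaine formation is reversible. The chiral sulfide is stoichiometric, and which enantiomer leads to 2R is open. The product ester sits in carbonate, where retro-oxa-Michael opening would destroy C2. The benzyl ether of A6 cannot be hydrogenolysed once the cinnamamide is present.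
- **Comparison.** Structurally both plans close the heterocycle by two bonds in one operation, but here C2 is created during ring closure, whereas the chosen plan sets both centres beforehand. Mechanistically it is a stepwise ionic process whose stereocontrol is reagent-based and less assured. On step economy it is better (roughly eight to nine steps), and on delivering trans directly it is the equal of the chosen plan.

**Alternative 3:** The cuts are O1–C2 and the bond from C3 to the carboxyl carbon; the precursor is the stilbene A7 (3-{(E)-2-[4-(benzyloxy)phenyl]ethenyl}-4-hydroxybenzaldehyde).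
- **Forward step.** Pd(OCOCF3)2 with a chiral bisoxazoline would activate the alkene. The phenol oxygen attacks the aryl-bearing alkene carbon (anti-oxypalladation, O1–C2), CO inserts into the C3–Pd bond with retention, and methanol cleaves the acyl palladium to the methyl ester A8. p-Benzoquinone returns zerovalent palladium to the divalent state.
- **In favour.** It is catalytic and gives the ester carbon and both stereocentres in one step. Anti addition to the E alkene followed by retentive carbonylation corresponds to trans. The C5 aldehyde would give the acrylic acid by a Knoevenagel–Doebner or Horner–Wadsworth–Emmons reaction, and A7 is only a few steps from commercial material.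
- **Against.** The closure is 5-endo-trig onto an internal conjugated alkene, and the phenol is deactivated by the para-formyl group. The benzylic C3–Pd intermediate has a syn hydrogen on C2, so β-hydride elimination to the aromatic benzofuran A9 should compete strongly with CO insertion. CO also competes with the alkene for divalent palladium. Enantioselective oxycarbonylations have their analogies in exo closures of alkenols, not in this endo mode. The benzyl ether has the same drawback as in alternative 2.
- **Comparison.** On step economy this would be the shortest plan of all and is better than the chosen one. Structurally it is as direct as alternative 1. Mechanistically it is the least supported of the four; the chosen plan is longer but each of its steps rests on closer analogy. The final amidation and deprotection are the same, so there they are equal.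

Key step: step 9

## Remarks on the chemistry

- Atom numbers are those of 1-benzofuran (O1, C2, C3, C3a, C4–C7, C7a).
- Assumption: the target is taken as the neutral bis-guanidine of the SMILES; step 16 would deliver it as its bis(trifluoroacetate) salt.
- The allenylzinc addition goes with net inversion at the propargylic carbon, so 7 must be R. This requires the S enantiomer of the glyceraldehyde acetonide 1.
- The phenol is carried as a tert-butyl ether, not a benzyl ether. A benzyl ether could not be removed at the end without reducing the cinnamamide; the tert-butyl ether falls in the same acid step as the Boc groups.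
- The primary carbinol is carried as a triisopropylsilyl ether, not a tert-butyldimethylsilyl ether. The smaller group could migrate to the neighbouring secondary alkoxide in step 7, and the primary alkoxide would then be arylated.
- The alkyne carbon stays silylated until the copper step is over. A free terminal alkyne would form a copper acetylide and couple with 11.
- The skeletons of key-step precursor 13 and product 15 are otherwise unchanged.

## Route

Step 1
Reactants: 1 (4S)-2,2-dimethyl-1,3-dioxolane-4-carbaldehyde [(S)-2,3-O-isopropylideneglyceraldehyde]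
Product: 2 (4R)-4-(2,2-dibromoethenyl)-2,2-dimethyl-1,3-dioxolane
Conditions: CBr4 (2 equiv), PPh3 (4 equiv), CH2Cl2, 0 °C
Reagents that add atoms: carbon tetrabromide, BrC(Br)(Br)Br
Why: Corey–Fuchs dibromo-olefination (Wittig-type reaction of Ph3P=CBr2 with the aldehyde); the medium is not basic enough to enolise the α-alkoxy aldehyde, and the descriptor changes from S to R only because the new substituent ranks below CH2O.

Step 2
Reactants: 2 (4R)-4-(2,2-dibromoethenyl)-2,2-dimethyl-1,3-dioxolane
Product: 4 (4R)-2,2-dimethyl-4-[(trimethylsilyl)ethynyl]-1,3-dioxolane, via lithium acetylide 3 (not isolated)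
Conditions: n-BuLi (2.2 equiv), THF, −78 °C; then TMSCl, −78 → 0 °C
Reagents that add atoms: chlorotrimethylsilane, C[Si](C)(C)Cl
Why: Second stage of the Corey–Fuchs alkyne synthesis: Br/Li exchange, α-elimination and 1,2-hydride shift (Fritsch–Buttenberg–Wiechell rearrangement) give the alkyne, a second equivalent of n-BuLi gives acetylide 3, and this is C-silylated; the stereocentre is not involved.

Step 3
Reactants: 4 (4R)-2,2-dimethyl-4-[(trimethylsilyl)ethynyl]-1,3-dioxolane
Product: 5 (2R)-4-(trimethylsilyl)but-3-yne-1,2-diol
Conditions: p-TsOH·H2O (cat.), MeOH, rt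
Reagents that add atoms: none
Why: Acid-catalysed transacetalisation to methanol frees the diol; an alkynylsilane is stable to mild acid and no stereocentre is touched.

Step 4
Reactants: 5 (2R)-4-(trimethylsilyl)but-3-yne-1,2-diol
Product: 6 (2R)-1-[(triisopropylsilyl)oxy]-4-(trimethylsilyl)but-3-yn-2-ol
Conditions: TIPSCl (1.05 equiv), imidazole, CH2Cl2, 0 °C → rt
Reagents that add atoms: chlorotriisopropylsilane, CC(C)[Si](Cl)(C(C)C)C(C)C
Why: Selective silylation of the less hindered primary hydroxyl by a bulky chlorosilane; the triisopropylsilyl group is chosen because it should not migrate to the secondary oxygen under the basic conditions of step 7.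

Step 5
Reactants: 6 (2R)-1-[(triisopropylsilyl)oxy]-4-(trimethylsilyl)but-3-yn-2-ol
Product: 7 (2R)-1-[(triisopropylsilyl)oxy]-4-(trimethylsilyl)but-3-yn-2-yl methanesulfonate
Conditions: MsCl, Et3N, CH2Cl2, −40 → 0 °C; used without chromatography
Reagents that add atoms: methanesulfonyl chloride, CS(=O)(=O)Cl
Why: O-sulfonylation of the propargylic alcohol; the C–O bond is not broken, so the R configuration is kept.

Step 6
Reactants: 7 (2R)-1-[(triisopropylsilyl)oxy]-4-(trimethylsilyl)but-3-yn-2-yl methanesulfonate, 8 4-(tert-butoxy)benzaldehyde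
Product: 10 (1R,2S)-1-(4-tert-butoxyphenyl)-2-{[(triisopropylsilyl)oxy]methyl}-4-(trimethylsilyl)but-3-yn-1-ol, via allenylzinc reagent 9 (not isolated)
Conditions: Pd(OAc)2 (5 mol %), PPh3 (5 mol %), Et2Zn (3 equiv), THF, −78 → −20 °C; aq. NH4Cl
Reagents that add atoms: none
Why: Palladium-catalysed, zinc-mediated propargylation: zerovalent palladium attacks the alkyne terminus anti to the leaving mesylate (SN2'), transmetalation with retention gives allenylzinc 9, and 9 adds to the aldehyde by SE2' through a closed six-membered transition state with the aryl group turned away from the allenyl substituent (anti). The new C–C bond forms on the face opposite to the departed mesylate, so the R mesylate gives 2S, and the cyclic transition state then sets 1R.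

Step 7
Reactants: 10 (1R,2S)-1-(4-tert-butoxyphenyl)-2-{[(triisopropylsilyl)oxy]methyl}-4-(trimethylsilyl)but-3-yn-1-ol, 11 2-bromofuran
Product: 12 2-{[(1R,2S)-1-(4-tert-butoxyphenyl)-2-{[(triisopropylsilyl)oxy]methyl}-4-(trimethylsilyl)but-3-yn-1-yl]oxy}furan
Conditions: CuI (10 mol %), 3,4,7,8-tetramethyl-1,10-phenanthroline (20 mol %), Cs2CO3 (2 equiv), 11 (3 equiv), PhMe, 90 °C, sealed tube, degassed
Reagents that add atoms: none
Why: Ullmann-type C–O coupling of an aliphatic alcohol with a heteroaryl bromide under monovalent copper/phenanthroline catalysis; the carbinol C–O bond is not broken, so C1 keeps its configuration, the C-silylated alkyne cannot form a copper acetylide, and the basic medium suits the acid-labile 2-alkoxyfuran.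

Step 8
Reactants: 12 2-{[(1R,2S)-1-(4-tert-butoxyphenyl)-2-{[(triisopropylsilyl)oxy]methyl}-4-(trimethylsilyl)but-3-yn-1-yl]oxy}furan
Product: 13 2-{[(1R,2S)-1-(4-tert-butoxyphenyl)-2-{[(triisopropylsilyl)oxy]methyl}but-3-yn-1-yl]oxy}furan
Conditions: K2CO3 (cat.), MeOH/THF, 0 °C → rt
Reagents that add atoms: none
Why: Methoxide-induced protodesilylation of the alkynylsilane; the silyl ether, the aryl tert-butyl ether and the furyl ether are stable to carbonate in methanol.

Step 9
Reactants: 13 2-{[(1R,2S)-1-(4-tert-butoxyphenyl)-2-{[(triisopropylsilyl)oxy]methyl}but-3-yn-1-yl]oxy}furan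
Product: 15 (2R,3S)-2-(4-tert-butoxyphenyl)-3-{[(triisopropylsilyl)oxy]methyl}-2,3-dihydro-1-benzofuran-5-ol, via oxanorbornadiene cycloadduct 14 (not isolated)
Conditions: PhMe (0.01 M), i-Pr2NEt (0.2 equiv), BHT (5 mol %), degassed, sealed tube, 150–170 °C
Reagents that add atoms: none
Why: Intramolecular [4+2] cycloaddition of the electron-rich 2-alkoxyfuran (diene carbons becoming C7a, C7, C6 and C5) with the tethered terminal alkyne (C3a and C4) gives the 7-oxanorbornadiene 14; its bridgehead C7a is a ketal carbon, so the C7a–O bridge bond ionises with lone-pair help from O1, and loss of the C5 proton aromatises the ring and leaves the former furan oxygen as the C5 phenol. The closest known reaction type is the intramolecular furan Diels–Alder/ring-opening sequence of 2-amino- and 2-amidofurans that carry the dienophile on the heteroatom, together with the intermolecular conversion of 2-methoxyfuran and alkynes into 4-methoxyphenols. The dihydrofuran ring closes through the C3a–C7a bond in a 5-exo mode with respect to the alkyne (three-atom tether O1–C2–C3, C4 left outside the new ring); the benzo ring closes as the six-membered ring of the [4+2] adduct (C3a–C7a and C4–C5) and is then aromatised. No lasting stereocentre is created: the bridgehead centres of 14 vanish on aromatisation, and C2 and C3 are carried over from 10 because neither takes part in bond formation and C3 bears a CH2OSi group, not a carbonyl group. Regiochemistry is fixed by the tether, which allows only the fused mode, and the direction of bridge opening is fixed by O1, since only cleavage at C7a gives an oxygen-stabilised cation next to a carbon (C5) that still has a hydrogen to lose. The trans aryl and silyloxymethyl groups favour the folded conformer of the tether (Thorpe–Ingold type effect), and irreversible aromatisation withdraws 14 from the retro-Diels–Alder equilibrium. The amine buffer and the dilute, oxygen-free conditions protect the ketene-acetal-like furan from acid and from the product phenol.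

Step 10
Reactants: 15 (2R,3S)-2-(4-tert-butoxyphenyl)-3-{[(triisopropylsilyl)oxy]methyl}-2,3-dihydro-1-benzofuran-5-ol
Product: 16 (2R,3S)-2-(4-tert-butoxyphenyl)-3-{[(triisopropylsilyl)oxy]methyl}-2,3-dihydro-1-benzofuran-5-yl trifluoromethanesulfonate
Conditions: PhNTf2, Et3N, DMAP (cat.), CH2Cl2, 0 °C → rt
Reagents that add atoms: N-phenylbis(trifluoromethanesulfonimide), O=S(=O)(N(c1ccccc1)S(=O)(=O)C(F)(F)F)C(F)(F)F
Why: Sulfonylation of the phenoxide with a mild triflyl donor; no strong acid is set free, so the tert-butyl ether and the silyl ether remain.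

Step 11
Reactants: 16 (2R,3S)-2-(4-tert-butoxyphenyl)-3-{[(triisopropylsilyl)oxy]methyl}-2,3-dihydro-1-benzofuran-5-yl trifluoromethanesulfonate, 17 acrylic acid
Product: 18 (2E)-3-[(2R,3S)-2-(4-tert-butoxyphenyl)-3-{[(triisopropylsilyl)oxy]methyl}-2,3-dihydro-1-benzofuran-5-yl]prop-2-enoic acid
Conditions: Pd(OAc)2 (5 mol %), 1,3-bis(diphenylphosphino)propane (6 mol %), Et3N (4 equiv), DMF, 90 °C; aq. citric acid work-up
Reagents that add atoms: none
Why: Mizoroki–Heck reaction: oxidative addition of the aryl triflate to zerovalent palladium, syn insertion of the acrylate and syn β-hydride elimination give the E alkene; C2 and C3 are remote and C3 still has no acidifying group.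

Step 12
Reactants: 18 (2E)-3-[(2R,3S)-2-(4-tert-butoxyphenyl)-3-{[(triisopropylsilyl)oxy]methyl}-2,3-dihydro-1-benzofuran-5-yl]prop-2-enoic acid
Product: 19 (2E)-3-[(2R,3S)-2-(4-tert-butoxyphenyl)-3-(hydroxymethyl)-2,3-dihydro-1-benzofuran-5-yl]prop-2-enoic acid
Conditions: TBAF (3 equiv), THF, 0 °C → rt; aq. NH4Cl
Reagents that add atoms: none
Why: Fluoride cleaves the Si–O bond; the carboxylate, the alkene and the aryl tert-butyl ether are inert.

Step 13
Reactants: 19 (2E)-3-[(2R,3S)-2-(4-tert-butoxyphenyl)-3-(hydroxymethyl)-2,3-dihydro-1-benzofuran-5-yl]prop-2-enoic acid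
Product: 21 (2R,3R)-2-(4-tert-butoxyphenyl)-5-[(1E)-2-carboxyethenyl]-2,3-dihydro-1-benzofuran-3-carboxylic acid, via aldehyde 20 (not isolated)
Conditions: TEMPO (20 mol %), PhI(OAc)2 (2.5 equiv), MeCN/H2O (1:1), rt
Reagents that add atoms: water, O
Why: Oxoammonium oxidation (TEMPO with PhI(OAc)2 as terminal oxidant) takes the primary alcohol to aldehyde 20 and, through its hydrate, to the acid under near-neutral conditions; if C3 epimerised at the aldehyde stage it would only settle in the more stable trans form, and the C3 descriptor changes from S to R by priority only.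

Step 14
Reactants: 22 butane-1,4-diamine, 23 N,N'-bis(tert-butoxycarbonyl)-1H-pyrazole-1-carboxamidine
Product: 24 N-(4-aminobutyl)-N',N''-bis(tert-butoxycarbonyl)guanidine (di-Boc-agmatine)
Conditions: 22 (5 equiv), CH2Cl2, rt
Reagents that add atoms: none
Why: Guanylation of a primary amine by addition–elimination at the amidine carbon with pyrazole as leaving group; the excess of diamine ensures that only one nitrogen reacts.

Step 15
Reactants: 21 (2R,3R)-2-(4-tert-butoxyphenyl)-5-[(1E)-2-carboxyethenyl]-2,3-dihydro-1-benzofuran-3-carboxylic acid, 24 N-(4-aminobutyl)-N',N''-bis(tert-butoxycarbonyl)guanidine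
Product: 25 (2R,3R)-N-{4-[N',N''-bis(tert-butoxycarbonyl)guanidino]butyl}-5-[(1E)-3-({4-[N',N''-bis(tert-butoxycarbonyl)guanidino]butyl}amino)-3-oxoprop-1-en-1-yl]-2-(4-tert-butoxyphenyl)-2,3-dihydro-1-benzofuran-3-carboxamide
Conditions: 24 (2.4 equiv), EDC·HCl (2.4 equiv), HOBt, i-Pr2NEt (2.4 equiv), DMF, 0 °C → rt
Reagents that add atoms: none
Why: Carbodiimide/HOBt amide coupling at both carboxyl groups with the only nucleophilic nitrogen of 24; the weakly basic conditions limit deprotonation at C3, and epimerisation there would again lead to trans.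

Step 16
Reactants: 25 (2R,3R)-N-{4-[N',N''-bis(tert-butoxycarbonyl)guanidino]butyl}-5-[(1E)-3-({4-[N',N''-bis(tert-butoxycarbonyl)guanidino]butyl}amino)-3-oxoprop-1-en-1-yl]-2-(4-tert-butoxyphenyl)-2,3-dihydro-1-benzofuran-3-carboxamide
Product: 26 (2R,3R)-N-(4-guanidinobutyl)-5-{(1E)-3-[(4-guanidinobutyl)amino]-3-oxoprop-1-en-1-yl}-2-(4-hydroxyphenyl)-2,3-dihydro-1-benzofuran-3-carboxamide (CNP0497893.1)
Conditions: TFA/CH2Cl2 (1:1), H2O (2 %), 0 °C → rt
Reagents that add atoms: none
Why: Acidolysis of the four tert-butyl carbamates (loss of isobutene and CO2) and of the aryl tert-butyl ether in one operation; the carbonyl group on C3 disfavours ionisation of the C2–O1 bond, and neither the alkene nor the amides react.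

## Compound list

1 | (4S)-2,2-dimethyl-1,3-dioxolane-4-carbaldehyde | CC1(C)OC[C@@H](C=O)O1 | starting material
2 | (4R)-4-(2,2-dibromoethenyl)-2,2-dimethyl-1,3-dioxolane | CC1(C)OC[C@@H](C=C(Br)Br)O1 | intermediate
3 | lithium [(4R)-2,2-dimethyl-1,3-dioxolan-4-yl]acetylide (formed in the flask) | CC1(C)OC[C@@H](C#C[Li])O1 | intermediate
4 | (4R)-2,2-dimethyl-4-[(trimethylsilyl)ethynyl]-1,3-dioxolane | CC1(C)OC[C@@H](C#C[Si](C)(C)C)O1 | intermediate
5 | (2R)-4-(trimethylsilyl)but-3-yne-1,2-diol | OC[C@@H](C#C[Si](C)(C)C)O | intermediate
6 | (2R)-1-[(triisopropylsilyl)oxy]-4-(trimethylsilyl)but-3-yn-2-ol | CC(C)[Si](C(C)C)(C(C)C)OC[C@@H](C#C[Si](C)(C)C)O | intermediate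
7 | (2R)-1-[(triisopropylsilyl)oxy]-4-(trimethylsilyl)but-3-yn-2-yl methanesulfonate | CC(C)[Si](C(C)C)(C(C)C)OC[C@@H](C#C[Si](C)(C)C)OS(C)(=O)=O | intermediate
8 | 4-(tert-butoxy)benzaldehyde | CC(C)(C)Oc1ccc(C=O)cc1 | starting material
9 | ethyl{(aR)-4-[(triisopropylsilyl)oxy]-1-(trimethylsilyl)buta-1,2-dien-1-yl}zinc (formed in the flask) | CC[Zn]C([Si](C)(C)C)=[C@]=C([H])CO[Si](C(C)C)(C(C)C)C(C)C | intermediate
10 | (1R,2S)-1-(4-tert-butoxyphenyl)-2-{[(triisopropylsilyl)oxy]methyl}-4-(trimethylsilyl)but-3-yn-1-ol | C[Si](C)(C)C#C[C@@H](CO[Si](C(C)C)(C(C)C)C(C)C)[C@H](c1ccc(OC(C)(C)C)cc1)O | intermediate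
11 | 2-bromofuran | Brc1ccco1 | starting material
12 | 2-{[(1R,2S)-1-(4-tert-butoxyphenyl)-2-{[(triisopropylsilyl)oxy]methyl}-4-(trimethylsilyl)but-3-yn-1-yl]oxy}furan | C[Si](C)(C)C#C[C@@H](CO[Si](C(C)C)(C(C)C)C(C)C)[C@H](c1ccc(OC(C)(C)C)cc1)Oc1ccco1 | intermediate
13 | 2-{[(1R,2S)-1-(4-tert-butoxyphenyl)-2-{[(triisopropylsilyl)oxy]methyl}but-3-yn-1-yl]oxy}furan (key-step precursor) | C#C[C@@H](CO[Si](C(C)C)(C(C)C)C(C)C)[C@H](c1ccc(OC(C)(C)C)cc1)Oc1ccco1 | intermediate
14 | (2R,3S)-2-(4-tert-butoxyphenyl)-3-{[(triisopropylsilyl)oxy]methyl}-2,3-dihydro-5H-5,7a-epoxy-1-benzofuran (formed in the flask; the bridgehead carbons C5 and C7a are not controlled and either epimer leads to 15) | C12=CC3C=CC1(O3)O[C@@H](c1ccc(OC(C)(C)C)cc1)[C@@H]2CO[Si](C(C)C)(C(C)C)C(C)C | intermediate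
15 | (2R,3S)-2-(4-tert-butoxyphenyl)-3-{[(triisopropylsilyl)oxy]methyl}-2,3-dihydro-1-benzofuran-5-ol (key-step product) | Oc1ccc2c(c1)[C@@H](CO[Si](C(C)C)(C(C)C)C(C)C)[C@H](c1ccc(OC(C)(C)C)cc1)O2 | intermediate
16 | (2R,3S)-2-(4-tert-butoxyphenyl)-3-{[(triisopropylsilyl)oxy]methyl}-2,3-dihydro-1-benzofuran-5-yl trifluoromethanesulfonate | O=S(=O)(Oc1ccc2c(c1)[C@@H](CO[Si](C(C)C)(C(C)C)C(C)C)[C@H](c1ccc(OC(C)(C)C)cc1)O2)C(F)(F)F | intermediate
17 | acrylic acid | C=CC(=O)O | starting material
18 | (2E)-3-[(2R,3S)-2-(4-tert-butoxyphenyl)-3-{[(triisopropylsilyl)oxy]methyl}-2,3-dihydro-1-benzofuran-5-yl]prop-2-enoic acid | OC(=O)/C=C/c1ccc2c(c1)[C@@H](CO[Si](C(C)C)(C(C)C)C(C)C)[C@H](c1ccc(OC(C)(C)C)cc1)O2 | intermediate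
19 | (2E)-3-[(2R,3S)-2-(4-tert-butoxyphenyl)-3-(hydroxymethyl)-2,3-dihydro-1-benzofuran-5-yl]prop-2-enoic acid | OC(=O)/C=C/c1ccc2c(c1)[C@@H](CO)[C@H](c1ccc(OC(C)(C)C)cc1)O2 | intermediate
20 | (2E)-3-[(2R,3R)-2-(4-tert-butoxyphenyl)-3-formyl-2,3-dihydro-1-benzofuran-5-yl]prop-2-enoic acid (formed in the flask) | OC(=O)/C=C/c1ccc2c(c1)[C@@H](C=O)[C@H](c1ccc(OC(C)(C)C)cc1)O2 | intermediate
21 | (2R,3R)-2-(4-tert-butoxyphenyl)-5-[(1E)-2-carboxyethenyl]-2,3-dihydro-1-benzofuran-3-carboxylic acid | OC(=O)/C=C/c1ccc2c(c1)[C@@H](C(=O)O)[C@H](c1ccc(OC(C)(C)C)cc1)O2 | intermediate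
22 | butane-1,4-diamine | NCCCCN | starting material
23 | N,N'-bis(tert-butoxycarbonyl)-1H-pyrazole-1-carboxamidine | CC(C)(C)OC(=O)NC(=NC(=O)OC(C)(C)C)n1cccn1 | starting material
24 | N-(4-aminobutyl)-N',N''-bis(tert-butoxycarbonyl)guanidine | NCCCCNC(=NC(=O)OC(C)(C)C)NC(=O)OC(C)(C)C | intermediate
25 | (2R,3R)-N-{4-[N',N''-bis(tert-butoxycarbonyl)guanidino]butyl}-5-[(1E)-3-({4-[N',N''-bis(tert-butoxycarbonyl)guanidino]butyl}amino)-3-oxoprop-1-en-1-yl]-2-(4-tert-butoxyphenyl)-2,3-dihydro-1-benzofuran-3-carboxamide | CC(C)(C)OC(=O)NC(=NC(=O)OC(C)(C)C)NCCCCNC(=O)/C=C/c1ccc2c(c1)[C@@H](C(=O)NCCCCNC(=NC(=O)OC(C)(C)C)NC(=O)OC(C)(C)C)[C@H](c1ccc(OC(C)(C)C)cc1)O2 | intermediate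
26 | (2R,3R)-N-(4-guanidinobutyl)-5-{(1E)-3-[(4-guanidinobutyl)amino]-3-oxoprop-1-en-1-yl}-2-(4-hydroxyphenyl)-2,3-dihydro-1-benzofuran-3-carboxamide | NC(N)=NCCCCNC(=O)/C=C/c1ccc2c(c1)[C@@H](C(=O)NCCCCN=C(N)N)[C@H](c1ccc(O)cc1)O2 | target

## Step count and least certain steps

Total: 16 steps. Longest linear sequence: 15 steps (steps 1–13, 15 and 16); step 14 is a one-step side branch.

**Key step (step 9).**
- **Risk.** The unactivated alkyne may add more slowly than the 2-alkoxyfuran decomposes. Possible decomposition paths are acid-induced hydrolysis or oligomerisation of the furan, O-to-C migration of the 4-alkoxybenzyl group by ionisation of the benzylic C–O bond, and retro-cycloaddition of 14 before the bridge opens.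
- **Fallback.** It sets out from 8 and rejoins at 15.
  - A Horner–Wadsworth–Emmons reaction with triethyl phosphonoacetate would give ethyl (2E)-3-(4-tert-butoxyphenyl)prop-2-enoate F1.
  - Reduction with i-Bu2AlH would give (2E)-3-(4-tert-butoxyphenyl)prop-2-en-1-ol F2.
  - Silylation with TIPSCl would give {[(2E)-3-(4-tert-butoxyphenyl)prop-2-en-1-yl]oxy}tri(propan-2-yl)silane F3.
  - F3 would then undergo the acid-promoted formal [3+2] annulation of electron-rich styrenes with 1,4-benzoquinone under a chiral BINOL-derived phosphoric acid. The alkene carbon that becomes C3 adds to the activated quinone, the benzylic cation at C2 is captured by the quinone oxygen, and tautomerisation gives the trans 5-hydroxy-dihydrobenzofuran 15.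
  - Enantiocontrol is less secure in this sequence; if it is inadequate, racemic 15 would be resolved on a chiral stationary phase.

**Step 7.**
- **Risk.** C–O bond formation at a hindered secondary alkoxide may be slow. Alkoxide-induced loss of the alkynyl silyl group followed by copper acetylide coupling, or decomposition of the volatile bromofuran, could then take over.
- **Fallback.** It sets out from 10 and rejoins at 15, using nucleophilic aromatic substitution on an activated furan in place of copper catalysis.
  - The sodium alkoxide of 10 (NaH, THF, 0 °C) would displace the nitro group of methyl 5-nitrofuran-2-carboxylate to give methyl 5-{[(1R,2S)-1-(4-tert-butoxyphenyl)-2-{[(triisopropylsilyl)oxy]methyl}-4-(trimethylsilyl)but-3-yn-1-yl]oxy}furan-2-carboxylate F4.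
  - LiOH in THF/MeOH/H2O would cleave both the methyl ester and the alkynyl silyl group to give 5-{[(1R,2S)-1-(4-tert-butoxyphenyl)-2-{[(triisopropylsilyl)oxy]methyl}but-3-yn-1-yl]oxy}furan-2-carboxylic acid F5.
  - F5 would be heated with Et3N in toluene at 150–170 °C. If the electron-rich furoic acid decarboxylates first, 13 forms and goes on to 15. If cycloaddition comes first, the carboxyl group sits on C5 of the bridged adduct and leaves as CO2 in the aromatisation. Both paths end at 15.
  - The push–pull furan of F5 is a poorer diene than 13, which is the price of this detour.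

**Step 6.**
- **Risk.** Anti selectivity may be eroded with an electron-rich aromatic aldehyde, chirality transfer may be incomplete, or silanolate may be lost from the allenylzinc by 1,4-elimination.
- **Fallback.** It sets out from 8 and rejoins at 10, replacing the allenylmetal addition by an auxiliary-controlled aldol reaction.
  - 4-(Trimethylsilyl)but-3-ynoic acid would be attached to (4R)-4-benzyl-1,3-oxazolidin-2-one through its pivaloyl mixed anhydride to give (4R)-4-benzyl-3-[4-(trimethylsilyl)but-3-ynoyl]-1,3-oxazolidin-2-one F6.
  - The Evans syn-aldol reaction with 8 (Bu2BOTf, i-Pr2NEt, CH2Cl2, −78 °C) would give (4R)-4-benzyl-3-[(2R,3R)-3-(4-tert-butoxyphenyl)-3-hydroxy-2-[(trimethylsilyl)ethynyl]propanoyl]-1,3-oxazolidin-2-one F7. The syn relationship read along the carbonyl chain is the anti relationship required when the chain is read through the alkyne.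
  - LiBH4 would remove the auxiliary reductively to give (1R,2S)-1-(4-tert-butoxyphenyl)-2-[(trimethylsilyl)ethynyl]propane-1,3-diol F8.
  - Selective silylation of the primary hydroxyl with TIPSCl/imidazole would give 10.

**Step 13.**
- **Risk.** The ring oxygen may be lost by β-elimination from the transient aldehyde 20, which opens the dihydrofuran and erases C2, or the oxidant may attack the electron-rich cinnamic acid.
- **Fallback.** It sets out from 16 and rejoins at 25, moving the oxidation ahead of the alkene and installing the two arms separately.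
  - TBAF would give (2R,3S)-2-(4-tert-butoxyphenyl)-3-(hydroxymethyl)-2,3-dihydro-1-benzofuran-5-yl trifluoromethanesulfonate F9.
  - Dess–Martin periodinane buffered with NaHCO3 would give (2R,3R)-2-(4-tert-butoxyphenyl)-3-formyl-2,3-dihydro-1-benzofuran-5-yl trifluoromethanesulfonate F10.
  - Pinnick oxidation (NaClO2, NaH2PO4, 2-methyl-2-butene) would give (2R,3R)-2-(4-tert-butoxyphenyl)-5-{[(trifluoromethyl)sulfonyl]oxy}-2,3-dihydro-1-benzofuran-3-carboxylic acid F11.
  - EDC/HOBt coupling with 24 would give (2R,3R)-N-{4-[N',N''-bis(tert-butoxycarbonyl)guanidino]butyl}-2-(4-tert-butoxyphenyl)-5-{[(trifluoromethyl)sulfonyl]oxy}-2,3-dihydro-1-benzofuran-3-carboxamide F12.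
  - A Heck reaction of F12 with N-{4-[N',N''-bis(tert-butoxycarbonyl)guanidino]butyl}prop-2-enamide F13 (from 24 and acryloyl chloride) would give 25.

## Further compounds

F1 | step 9 | ethyl (2E)-3-(4-tert-butoxyphenyl)prop-2-enoate | CCOC(=O)/C=C/c1ccc(OC(C)(C)C)cc1
F2 | step 9 | (2E)-3-(4-tert-butoxyphenyl)prop-2-en-1-ol | OC/C=C/c1ccc(OC(C)(C)C)cc1
F3 | step 9 | {[(2E)-3-(4-tert-butoxyphenyl)prop-2-en-1-yl]oxy}tri(propan-2-yl)silane | CC(C)[Si](C(C)C)(C(C)C)OC/C=C/c1ccc(OC(C)(C)C)cc1
F4 | step 7 | methyl 5-{[(1R,2S)-1-(4-tert-butoxyphenyl)-2-{[(triisopropylsilyl)oxy]methyl}-4-(trimethylsilyl)but-3-yn-1-yl]oxy}furan-2-carboxylate | C[Si](C)(C)C#C[C@@H](CO[Si](C(C)C)(C(C)C)C(C)C)[C@H](c1ccc(OC(C)(C)C)cc1)Oc1ccc(C(=O)OC)o1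
F5 | step 7 | 5-{[(1R,2S)-1-(4-tert-butoxyphenyl)-2-{[(triisopropylsilyl)oxy]methyl}but-3-yn-1-yl]oxy}furan-2-carboxylic acid | C#C[C@@H](CO[Si](C(C)C)(C(C)C)C(C)C)[C@H](c1ccc(OC(C)(C)C)cc1)Oc1ccc(C(=O)O)o1
F6 | step 6 | (4R)-4-benzyl-3-[4-(trimethylsilyl)but-3-ynoyl]-1,3-oxazolidin-2-one | C[Si](C)(C)C#CCC(=O)N1[C@H](Cc2ccccc2)COC1=O
F7 | step 6 | (4R)-4-benzyl-3-[(2R,3R)-3-(4-tert-butoxyphenyl)-3-hydroxy-2-[(trimethylsilyl)ethynyl]propanoyl]-1,3-oxazolidin-2-one | C[Si](C)(C)C#C[C@@H](C(=O)N1[C@H](Cc2ccccc2)COC1=O)[C@H](c1ccc(OC(C)(C)C)cc1)O
F8 | step 6 | (1R,2S)-1-(4-tert-butoxyphenyl)-2-[(trimethylsilyl)ethynyl]propane-1,3-diol | C[Si](C)(C)C#C[C@@H](CO)[C@H](c1ccc(OC(C)(C)C)cc1)O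
F9 | step 13 | (2R,3S)-2-(4-tert-butoxyphenyl)-3-(hydroxymethyl)-2,3-dihydro-1-benzofuran-5-yl trifluoromethanesulfonate | O=S(=O)(Oc1ccc2c(c1)[C@@H](CO)[C@H](c1ccc(OC(C)(C)C)cc1)O2)C(F)(F)F
F10 | step 13 | (2R,3R)-2-(4-tert-butoxyphenyl)-3-formyl-2,3-dihydro-1-benzofuran-5-yl trifluoromethanesulfonate | O=S(=O)(Oc1ccc2c(c1)[C@@H](C=O)[C@H](c1ccc(OC(C)(C)C)cc1)O2)C(F)(F)F
F11 | step 13 | (2R,3R)-2-(4-tert-butoxyphenyl)-5-{[(trifluoromethyl)sulfonyl]oxy}-2,3-dihydro-1-benzofuran-3-carboxylic acid | O=S(=O)(Oc1ccc2c(c1)[C@@H](C(=O)O)[C@H](c1ccc(OC(C)(C)C)cc1)O2)C(F)(F)F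
F12 | step 13 | (2R,3R)-N-{4-[N',N''-bis(tert-butoxycarbonyl)guanidino]butyl}-2-(4-tert-butoxyphenyl)-5-{[(trifluoromethyl)sulfonyl]oxy}-2,3-dihydro-1-benzofuran-3-carboxamide | O=S(=O)(Oc1ccc2c(c1)[C@@H](C(=O)NCCCCNC(=NC(=O)OC(C)(C)C)NC(=O)OC(C)(C)C)[C@H](c1ccc(OC(C)(C)C)cc1)O2)C(F)(F)F
F13 | step 13 | N-{4-[N',N''-bis(tert-butoxycarbonyl)guanidino]butyl}prop-2-enamide | C=CC(=O)NCCCCNC(=NC(=O)OC(C)(C)C)NC(=O)OC(C)(C)C
A1 | alternative 1 | methyl 2-[5-bromo-2-({4-[(triisopropylsilyl)oxy]benzyl}oxy)phenyl]-2-diazoacetate | COC(=O)C(=[N+]=[N-])c1cc(Br)ccc1OCc1ccc(O[Si](C(C)C)(C(C)C)C(C)C)cc1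
A2 | alternative 1 | methyl (2R,3S)-5-bromo-2-{4-[(triisopropylsilyl)oxy]phenyl}-2,3-dihydro-1-benzofuran-3-carboxylate (cis) | Brc1ccc2c(c1)[C@H](C(=O)OC)[C@H](c1ccc(O[Si](C(C)C)(C(C)C)C(C)C)cc1)O2
A3 | alternative 1 | methyl (2R,3R)-5-bromo-2-{4-[(triisopropylsilyl)oxy]phenyl}-2,3-dihydro-1-benzofuran-3-carboxylate (trans) | Brc1ccc2c(c1)[C@@H](C(=O)OC)[C@H](c1ccc(O[Si](C(C)C)(C(C)C)C(C)C)cc1)O2
A4 | alternative 2 | methyl 2-(5-bromo-2-hydroxyphenyl)-2-[(4-methylphenyl)sulfonyl]acetate (racemic) | COC(=O)C(c1cc(Br)ccc1O)S(=O)(=O)c1ccc(C)cc1
A5 | alternative 2 | (2R,5R)-1-[4-(benzyloxy)benzyl]-2,5-dimethylthiolan-1-ium bromide | C[C@@H]1CC[C@@H](C)[S+]1Cc1ccc(OCc2ccccc2)cc1.[Br-]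
A6 | alternative 2 | methyl (2R,3R)-2-[4-(benzyloxy)phenyl]-5-bromo-2,3-dihydro-1-benzofuran-3-carboxylate | Brc1ccc2c(c1)[C@@H](C(=O)OC)[C@H](c1ccc(OCc3ccccc3)cc1)O2
A7 | alternative 3 | 3-{(E)-2-[4-(benzyloxy)phenyl]ethenyl}-4-hydroxybenzaldehyde | O=Cc1ccc(O)c(/C=C/c2ccc(OCc3ccccc3)cc2)c1
A8 | alternative 3 | methyl (2R,3R)-2-[4-(benzyloxy)phenyl]-5-formyl-2,3-dihydro-1-benzofuran-3-carboxylate | O=Cc1ccc2c(c1)[C@@H](C(=O)OC)[C@H](c1ccc(OCc3ccccc3)cc1)O2
A9 | alternative 3 | 2-[4-(benzyloxy)phenyl]-1-benzofuran-5-carbaldehyde | O=Cc1ccc2oc(-c3ccc(OCc4ccccc4)cc3)cc2c1
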